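**Plan**

1. Numbering: tetralin C1 (bears ring C), C2 (carboxyl), C3 (hydroxymethyl), C4 (CH2); ring A is the fused methoxyphenol ring, ring B the carbocycle, ring C the pendant aryl. The retrosynthesis first removes the benzyl and acetonide groups and takes the C3 diol back to an exocyclic C3 methylene, then opens ring B at C4–C4a and C1–C2.
2. Enabling feature: C1 is doubly benzylic and para to O4' of ring C, so it can be the electrophilic carbon of a para-quinone methide. C4a of ring A is para to the C7 hydroxyl, so it is a phenolate carbon nucleophile. The unit C4a–C8a–C1 is thus an acceptor/donor pair that a three-carbon C2–C3–C4 donor/acceptor dipole can bridge.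
3. Forward: fragment 1 (sulfone 9, steps 1–5) and fragment 2 (allyl carbonate 15 carrying C2 as a dioxolanone, steps 6–9) are joined in step 10 by a palladium trimethylenemethane (3+3) annulation that makes ring B in one operation. Rings A and C come intact from 1 and 3.
4. Endgame: osmylation of the C3 methylene, hydrolysis, hydrogenolysis (steps 11–13).
5. Stereochemistry: C1 and C2 are set in step 10 (absolute sense from the chiral phosphoramidite on palladium, relative sense from the ring closure); C3 is set in step 11 by substrate control.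

Key step: step 10

Assumption: one enantiomer of the phosphoramidite ligand is taken to deliver the (1S,2S) series in step 10; it is identified by a test reaction.

**Route**

Step 1
Reactants: 1 5-bromo-2-methoxyphenol
Product: 2 (5-bromo-2-methoxyphenoxy)(tert-butyl)dimethylsilane
Conditions: TBSCl, imidazole, CH2Cl2, rt
Reagents that add atoms: tert-butyldimethylsilyl chloride, CC(C)(C)[Si](C)(C)Cl
Why: Imidazole-assisted silyl ether formation masks the acidic O–H so that the aryl bromide can later be turned into a Grignard reagent.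

Step 2
Reactants: 3 3,4,5-tris(benzyloxy)benzaldehyde
Product: 4 3,5-bis(benzyloxy)-4-hydroxybenzaldehyde
Conditions: NaSEt (1.1 equiv), DMF, 100 °C; then 1 M HCl
Reagents that add atoms: none
Why: Thiolate SN2 dealkylation of an aryl benzyl ether; only the O4 phenoxide is conjugated to the para formyl group and is the best leaving group, so the central ether should be cleaved selectively, as in the para-selective dealkylation of 3,4,5-trialkoxybenzaldehydes.

Step 3
Reactants: 2 (5-bromo-2-methoxyphenoxy)(tert-butyl)dimethylsilane; 4 3,5-bis(benzyloxy)-4-hydroxybenzaldehyde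
Product: 7 rac-2,6-bis(benzyloxy)-4-{[3-(tert-butyldimethylsilyloxy)-4-methoxyphenyl](hydroxy)methyl}phenol, via arylmagnesium bromide 5 (not isolated), via sodium phenolate 6 (not isolated)
Conditions: 2, Mg, THF, 45 °C; 4, NaH, THF, 0 °C; combine, 0 °C to rt; aq. NH4Cl
Reagents that add atoms: none
Why: Grignard addition to the aldehyde with the free phenol masked as its sodium salt; the carbinol is racemic, which does not matter because this carbon becomes sp2 in 16.

Step 4
Reactants: 7 rac-2,6-bis(benzyloxy)-4-{[3-(tert-butyldimethylsilyloxy)-4-methoxyphenyl](hydroxy)methyl}phenol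
Product: 8 rac-2,6-bis(benzyloxy)-4-[hydroxy(3-hydroxy-4-methoxyphenyl)methyl]phenol
Conditions: K2CO3 (0.3 equiv), MeOH, rt
Reagents that add atoms: none
Why: Base-catalysed methanolysis of an aryl silyl ether (aryloxide leaving group) frees the ring A phenol without touching the benzyl ethers.

Step 5
Reactants: 8 rac-2,6-bis(benzyloxy)-4-[hydroxy(3-hydroxy-4-methoxyphenyl)methyl]phenol
Product: 9 rac-2,6-bis(benzyloxy)-4-[(3-hydroxy-4-methoxyphenyl)(4-methylbenzenesulfonyl)methyl]phenol
Conditions: 4-methylbenzenesulfinic acid (1.3 equiv, freshly liberated from its sodium salt), MgSO4, CH2Cl2, rt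
Reagents that add atoms: 4-methylbenzenesulfinic acid, Cc1ccc(cc1)S(=O)O
Why: Acid-promoted SN1 substitution of the electron-rich para-hydroxybenzhydrol by sulfinate at sulfur should give a bench-stable sulfone of the kind routinely used to release para-quinone methides with base.

Step 6
Reactants: 10 3-methylbut-2-enoic acid
Product: 12 rac-2-hydroxy-3-methylbut-3-enoic acid, via allylic hydroperoxide 11 (not isolated)
Conditions: O2, visible light, tetraphenylporphyrin (cat.), CH2Cl2, 0 °C; then Me2S
Reagents that add atoms: dioxygen, O=O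
Why: Schenck ene reaction of singlet oxygen (oxygen adds at C2, hydrogen comes from a methyl group, the double bond moves to C3=CH2) followed by reduction of the hydroperoxide; the product is racemic and this centre is erased in step 10.

Step 7
Reactants: 12 rac-2-hydroxy-3-methylbut-3-enoic acid
Product: 13 rac-2,2-dimethyl-5-(prop-1-en-2-yl)-1,3-dioxolan-4-one
Conditions: 2,2-dimethoxypropane, PPTS (cat.), CH2Cl2, rt
Reagents that add atoms: 2,2-dimethoxypropane, COC(C)(C)OC
Why: Acid-catalysed transketalisation of the α-hydroxy acid gives the 1,3-dioxolan-4-one, which masks OH and CO2H together and makes the C–H between them an acidified cyclic enolate precursor.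

Step 8
Reactants: 13 rac-2,2-dimethyl-5-(prop-1-en-2-yl)-1,3-dioxolan-4-one
Product: 14 rac-5-(3-hydroxyprop-1-en-2-yl)-2,2-dimethyl-1,3-dioxolan-4-one
Conditions: SeO2 (0.3 equiv), tBuOOH (2 equiv), CH2Cl2, rt
Reagents that add atoms: tert-butyl hydroperoxide, CC(C)(C)OO
Why: SeO2 allylic oxidation (ene reaction then [2,3]-sigmatropic shift) should attack the methyl group of the 1,1-disubstituted alkene in preference to the electron-poor ring methine, giving the primary allylic alcohol.

Step 9
Reactants: 14 rac-5-(3-hydroxyprop-1-en-2-yl)-2,2-dimethyl-1,3-dioxolan-4-one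
Product: 15 rac-tert-butyl 2-(2,2-dimethyl-5-oxo-1,3-dioxolan-4-yl)prop-2-en-1-yl carbonate
Conditions: Boc2O, DMAP (cat.), CH2Cl2, 0 °C
Reagents that add atoms: di-tert-butyl dicarbonate, CC(C)(C)OC(=O)OC(=O)OC(C)(C)C
Why: DMAP-catalysed acylation gives the allylic tert-butyl carbonate, a leaving group that releases tert-butoxide as internal base on ionisation.

Step 10
Reactants: 9 rac-2,6-bis(benzyloxy)-4-[(3-hydroxy-4-methoxyphenyl)(4-methylbenzenesulfonyl)methyl]phenol; 15 rac-tert-butyl 2-(2,2-dimethyl-5-oxo-1,3-dioxolan-4-yl)prop-2-en-1-yl carbonate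
Product: 17 (1'S,4S)-1'-[3,5-bis(benzyloxy)-4-hydroxyphenyl]-7'-hydroxy-6'-methoxy-2,2-dimethyl-3'-methylidene-3',4'-dihydro-1'H-spiro[1,3-dioxolane-4,2'-naphthalen]-5-one, via quinone methide potassium phenolate 16 (not isolated)
Conditions: 9, KOtBu (2.05 equiv), THF, −40 °C; then 15 (1.3 equiv), Pd(dba)2 (5 mol %), BINOL phosphoramidite of bis(1-phenylethyl)amine (12 mol %, the diastereomer with the axis unlike both amine centres, its enantiomer chosen for the 1S,2S tetralin), THF, −20 °C to rt; AcOH quench
Reagents that add atoms: none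
Why: Proposed new method: KOtBu expels sulfinate from 9 to give quinone methide 16, zerovalent palladium ionises carbonate 15 and the liberated tert-butoxide removes the doubly activated dioxolanone C–H, and the resulting palladium trimethylenemethane zwitterion adds through its substituted carbon 1,6 to the methide carbon (C1–C2), after which the ring A phenolate attacks a terminus of the cationic π-allyl through its para carbon (C4–C4a) and tautomerises back to the phenol. The closest known reaction types are palladium trimethylenemethane (3+2) and (3+3) cycloadditions with Michael acceptors and dipoles, 1,6-additions of stabilised carbanions to para-quinone methides, and palladium-catalysed intramolecular Friedel–Crafts-type allylic alkylation of phenols. Ring B closes as a six-membered ring by attack on an allyl terminus with the central allyl carbon C3 inside the ring, so the other terminus is left as the exocyclic methylene. C1 and C2 arise in the conjugate addition; because addition of the stabilised dipole should be reversible, ring closure under the chiral phosphoramidite–palladium fragment selects the enantiomer and, within it, the isomer whose C1 aryl is pseudoaxial, anti to the lactone carbonyl and gauche only to the small ring oxygen on C2 (aryl cis to O; 1S,2S in tetralin numbering). The selectivities needed are bond formation at the substituted carbon of the dipole (the carbanion is localised there), para over ortho attack of ring A (C8 is flanked by the oxygen and the branched side chain), and ring A attack over ipso attack of ring C; the last is secured because a dearomatised spiro[4.5]dienone would re-ionise under zerovalent palladium whereas the tetralin is an aromatic sink.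

Step 11
Reactants: 17 (1'S,4S)-1'-[3,5-bis(benzyloxy)-4-hydroxyphenyl]-7'-hydroxy-6'-methoxy-2,2-dimethyl-3'-methylidene-3',4'-dihydro-1'H-spiro[1,3-dioxolane-4,2'-naphthalen]-5-one
Product: 18 (1'S,3'R,4S)-1'-[3,5-bis(benzyloxy)-4-hydroxyphenyl]-3',7'-dihydroxy-3'-(hydroxymethyl)-6'-methoxy-2,2-dimethyl-3',4'-dihydro-1'H-spiro[1,3-dioxolane-4,2'-naphthalen]-5-one
Conditions: K2OsO2(OH)4 (4 mol %), NMO (1.5 equiv), acetone–H2O, 0 °C to rt
Reagents that add atoms: 4-methylmorpholine 4-oxide, C[N+]1([O-])CCOCC1; water, O
Why: Catalytic osmylation should occur on the face of the C3 methylene opposite the pseudoaxial C1 aryl (1,3-related) and anti to the allylic C2–O bond, the usual preference for allylic ethers, so the new tertiary hydroxyl ends trans to the C2 oxygen (3R).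

Step 12
Reactants: 18 (1'S,3'R,4S)-1'-[3,5-bis(benzyloxy)-4-hydroxyphenyl]-3',7'-dihydroxy-3'-(hydroxymethyl)-6'-methoxy-2,2-dimethyl-3',4'-dihydro-1'H-spiro[1,3-dioxolane-4,2'-naphthalen]-5-one
Product: 19 (1S,2S,3R)-1-[3,5-bis(benzyloxy)-4-hydroxyphenyl]-2,3,7-trihydroxy-3-(hydroxymethyl)-6-methoxy-1,2,3,4-tetrahydronaphthalene-2-carboxylic acid
Conditions: LiOH·H2O (3 equiv), degassed THF–H2O, 0 °C; then 1 M HCl to pH 3
Reagents that add atoms: lithium hydroxide, [Li+].[OH-]
Why: Saponification of the dioxolanone (an activated ester) should release the tertiary α-hydroxy acid and acetone; no stereocentre is enolisable and oxygen is excluded to protect the phenolates.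

Step 13
Reactants: 19 (1S,2S,3R)-1-[3,5-bis(benzyloxy)-4-hydroxyphenyl]-2,3,7-trihydroxy-3-(hydroxymethyl)-6-methoxy-1,2,3,4-tetrahydronaphthalene-2-carboxylic acid
Product: 20 (1S,2S,3R)-2,3,7-trihydroxy-3-(hydroxymethyl)-6-methoxy-1-(3,4,5-trihydroxyphenyl)-1,2,3,4-tetrahydronaphthalene-2-carboxylic acid
Conditions: H2 (1 atm), Pd/C (palladium on carbon, 10 %), MeOH–THF, rt, argon work-up
Reagents that add atoms: none
Why: Hydrogenolysis of the two aryl benzyl ethers under neutral conditions should unveil the pyrogallol ring without touching the non-benzylic tertiary alcohols, C1–H or C4.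

**Compound list**

1 | 5-bromo-2-methoxyphenol | COc1ccc(Br)cc1O | starting material
2 | (5-bromo-2-methoxyphenoxy)(tert-butyl)dimethylsilane | COc1ccc(Br)cc1O[Si](C)(C)C(C)(C)C | intermediate
3 | 3,4,5-tris(benzyloxy)benzaldehyde | O=Cc1cc(OCc2ccccc2)c(OCc2ccccc2)c(OCc2ccccc2)c1 | starting material
4 | 3,5-bis(benzyloxy)-4-hydroxybenzaldehyde | O=Cc1cc(OCc2ccccc2)c(O)c(OCc2ccccc2)c1 | intermediate
5 | [3-(tert-butyldimethylsilyloxy)-4-methoxyphenyl]magnesium bromide | COc1ccc([Mg]Br)cc1O[Si](C)(C)C(C)(C)C | intermediate
6 | sodium 2,6-bis(benzyloxy)-4-formylphenolate | O=Cc1cc(OCc2ccccc2)c([O-])c(OCc2ccccc2)c1.[Na+] | intermediate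
7 | rac-2,6-bis(benzyloxy)-4-{[3-(tert-butyldimethylsilyloxy)-4-methoxyphenyl](hydroxy)methyl}phenol | COc1ccc(cc1O[Si](C)(C)C(C)(C)C)C(O)c1cc(OCc2ccccc2)c(O)c(OCc2ccccc2)c1 | intermediate
8 | rac-2,6-bis(benzyloxy)-4-[hydroxy(3-hydroxy-4-methoxyphenyl)methyl]phenol | COc1ccc(cc1O)C(O)c1cc(OCc2ccccc2)c(O)c(OCc2ccccc2)c1 | intermediate
9 | rac-2,6-bis(benzyloxy)-4-[(3-hydroxy-4-methoxyphenyl)(4-methylbenzenesulfonyl)methyl]phenol | COc1ccc(cc1O)C(c1cc(OCc2ccccc2)c(O)c(OCc2ccccc2)c1)S(=O)(=O)c1ccc(C)cc1 | intermediate
10 | 3-methylbut-2-enoic acid | CC(C)=CC(=O)O | starting material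
11 | rac-2-hydroperoxy-3-methylbut-3-enoic acid | C=C(C)C(OO)C(=O)O | intermediate
12 | rac-2-hydroxy-3-methylbut-3-enoic acid | C=C(C)C(O)C(=O)O | intermediate
13 | rac-2,2-dimethyl-5-(prop-1-en-2-yl)-1,3-dioxolan-4-one | C=C(C)C1OC(C)(C)OC1=O | intermediate
14 | rac-5-(3-hydroxyprop-1-en-2-yl)-2,2-dimethyl-1,3-dioxolan-4-one | C=C(CO)C1OC(C)(C)OC1=O | intermediate
15 | rac-tert-butyl 2-(2,2-dimethyl-5-oxo-1,3-dioxolan-4-yl)prop-2-en-1-yl carbonate | C=C(COC(=O)OC(C)(C)C)C1OC(C)(C)OC1=O | intermediate
16 | potassium 5-{[3,5-bis(benzyloxy)-4-oxocyclohexa-2,5-dien-1-ylidene]methyl}-2-methoxyphenolate (quinone methide) | COc1ccc(C=C2C=C(OCc3ccccc3)C(=O)C(OCc3ccccc3)=C2)cc1[O-].[K+] | intermediate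
17 | (1'S,4S)-1'-[3,5-bis(benzyloxy)-4-hydroxyphenyl]-7'-hydroxy-6'-methoxy-2,2-dimethyl-3'-methylidene-3',4'-dihydro-1'H-spiro[1,3-dioxolane-4,2'-naphthalen]-5-one (C1 aryl cis to the ring oxygen on C2) | COc1cc2c(cc1O)[C@H](c1cc(OCc3ccccc3)c(O)c(OCc3ccccc3)c1)[C@@]1(C(=O)OC(C)(C)O1)C(=C)C2 | intermediate
18 | (1'S,3'R,4S)-1'-[3,5-bis(benzyloxy)-4-hydroxyphenyl]-3',7'-dihydroxy-3'-(hydroxymethyl)-6'-methoxy-2,2-dimethyl-3',4'-dihydro-1'H-spiro[1,3-dioxolane-4,2'-naphthalen]-5-one | COc1cc2c(cc1O)[C@H](c1cc(OCc3ccccc3)c(O)c(OCc3ccccc3)c1)[C@@]1(C(=O)OC(C)(C)O1)[C@](O)(CO)C2 | intermediate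
19 | (1S,2S,3R)-1-[3,5-bis(benzyloxy)-4-hydroxyphenyl]-2,3,7-trihydroxy-3-(hydroxymethyl)-6-methoxy-1,2,3,4-tetrahydronaphthalene-2-carboxylic acid | COc1cc2c(cc1O)[C@H](c1cc(OCc3ccccc3)c(O)c(OCc3ccccc3)c1)[C@@](O)(C(=O)O)[C@](O)(CO)C2 | intermediate
20 | (1S,2S,3R)-2,3,7-trihydroxy-3-(hydroxymethyl)-6-methoxy-1-(3,4,5-trihydroxyphenyl)-1,2,3,4-tetrahydronaphthalene-2-carboxylic acid | COc1cc2c(cc1O)[C@H](c1cc(O)c(O)c(O)c1)[C@@](O)(C(=O)O)[C@](O)(CO)C2 | target

**Totals and risks**

Total step count: 13. Longest linear sequence: 8 steps (for example 1 → 2 → 7 → 8 → 9 → 17 → 18 → 19 → 20).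

Step 10 (proposed new method) is the riskiest. The π-allyl may be captured by the ipso carbon of ring C or by C8 instead of C4a, and facial discrimination in the C1–C2 bond formation may be poor. The fallback sets out from 9 and 15 and uses two separate known operations. First, a chiral bifunctional Brønsted-base catalyst (a cinchona squaramide or, for this weak carbon acid, a chiral iminophosphorane superbase) with aqueous K2CO3–toluene releases the quinone methide from 9 and mediates the enantioselective 1,6-addition of the dioxolanone carbon, giving the open-chain adduct tert-butyl 2-{(4S)-4-[(R)-[3,5-bis(benzyloxy)-4-hydroxyphenyl](3-hydroxy-4-methoxyphenyl)methyl]-2,2-dimethyl-5-oxo-1,3-dioxolan-4-yl}prop-2-en-1-yl carbonate F1. Second, Pd(PPh3)4 in THF closes ring B by intramolecular Friedel–Crafts-type allylic alkylation of the ring A phenol. The fallback comes back to the route at 17.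

Step 11 may fail through poor facial selectivity of osmylation at the hindered C3 methylene. The fallback sets out from 17 and replaces substrate control by reagent control: ligand-accelerated asymmetric dihydroxylation with K2OsO2(OH)4, the pseudo-enantiomeric (DHQD)2PHAL or (DHQ)2PHAL ligand that matches the required face, and NMO as reoxidant (slow addition, acetone–H2O), which spares the free phenols. It comes back at 18.

Step 8 may fail through over-oxidation to the enal, ene attack at the dioxolanone methine, or loss of the acetonide. The fallback sets out from 13: ene-type allylic chlorination with Ca(OCl)2 and CO2 in CH2Cl2–H2O gives the allylic chloride rac-5-(3-chloroprop-1-en-2-yl)-2,2-dimethyl-1,3-dioxolan-4-one F2. F2 then replaces 15 in step 10, where zerovalent palladium ionises the C–Cl bond and one further equivalent of KOtBu supplies the base that the carbonate no longer delivers. It comes back at 17.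

**Further compounds**

F1 | step 10 | tert-butyl 2-{(4S)-4-[(R)-[3,5-bis(benzyloxy)-4-hydroxyphenyl](3-hydroxy-4-methoxyphenyl)methyl]-2,2-dimethyl-5-oxo-1,3-dioxolan-4-yl}prop-2-en-1-yl carbonate | COc1ccc(cc1O)[C@H](c1cc(OCc2ccccc2)c(O)c(OCc2ccccc2)c1)[C@@]1(C(=O)OC(C)(C)O1)C(=C)COC(=O)OC(C)(C)C
F0 | step 11 | none | none
F2 | step 8 | rac-5-(3-chloroprop-1-en-2-yl)-2,2-dimethyl-1,3-dioxolan-4-one | C=C(CCl)C1OC(C)(C)OC1=O
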